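**Strategy.** With isochromene numbering, the 2H-pyran ring (O2–C1H2–C8a=C4a–C4=C3) is the valence tautomer of a Z-dienone O=C3–C4=C4a–C8a=C1H2 whose central bond C4a–C8a is held s-cis by ring A. The C1–O2 bond is therefore made last, by oxa-6π electrocyclisation. The dienone is generated and consumed in one flask: the enolate of a trans-epoxy methyl ketone attacks C4a of a ring A enol triflate that bears a sulfonylmethyl group on C8a, triflate leaves, sulfinate is lost by 1,6-elimination and the ring closes. Ring A, with ester and both carbinol centres, comes from a resorcinol by hydroxylative dearomatisation and dynamic desymmetrising transfer hydrogenation.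

Key step: step 9

Remark: bicycle atoms are numbered as in 1H-isochromene (C1, O2, C3, C4, C4a, C5–C8, C8a); 5-methoxy-2-methylbenzene-1,3-diol is taken as a catalogue compound.

Step 1
Reactants: 1 (E)-pent-3-en-2-one
Product: 2 1-[(2S,3R)-3-methyloxiran-2-yl]ethan-1-one
Conditions: La(OiPr)3 (5 mol %), (R)-BINOL (5 mol %), Ph3As=O (5 mol %), tBuOOH (1.2 equiv), 4 Å MS, THF, rt
Reagents that add atoms: tert-butyl hydroperoxide, CC(C)(C)OO
Why: Catalytic asymmetric nucleophilic (Weitz–Scheffer-type) epoxidation of an (E)-enone, in which the chiral lanthanum binaphtholate delivers the peroxide to one enone face so that both epoxide centres arise trans, with the (αS,βR) sense expected for the (R)-ligand.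

Step 2
Reactants: 3 orsellinic acid (2,4-dihydroxy-6-methylbenzoic acid)
Product: 4 tert-butyldimethylsilyl 2,4-bis(TBS-oxy)-6-methylbenzoate
Conditions: TBSCl (3.3 equiv), imidazole (6.5 equiv), DMF, rt
Reagents that add atoms: tert-butyl(chloro)dimethylsilane, C[Si](C)(Cl)C(C)(C)C
Why: Exhaustive silylation of both phenols and the acid (silyl ether and silyl ester formation) should proceed without any stereochemical issue.

Step 3
Reactants: 4 tert-butyldimethylsilyl 2,4-bis(TBS-oxy)-6-methylbenzoate
Product: 5 2,4-bis(TBS-oxy)-6-methylbenzoyl chloride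
Conditions: (COCl)2 (1.2 equiv), DMF (cat.), CH2Cl2, 0 °C to rt
Reagents that add atoms: oxalyl chloride, O=C(Cl)C(Cl)=O
Why: Direct conversion of a silyl ester into the acid chloride by the Vilsmeier chloride should leave the aryl silyl ethers untouched.

Step 4
Reactants: 6 5-methoxy-2-methylbenzene-1,3-diol
Product: 7 2-hydroxy-5-methoxy-2-methylcyclohex-4-ene-1,3-dione (racemic and configurationally labile)
Conditions: IBX (1.1 equiv, benzoic/isophthalic acid-stabilised formulation), THF, rt; then H2O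
Reagents that add atoms: 2-iodoxybenzoic acid (IBX), O=C1OI(=O)(O)c2ccccc12
Why: Hydroxylative phenol dearomatisation, in which the phenol oxygen binds pentavalent iodine and oxygen is delivered to the methyl-bearing ortho carbon flanked by both hydroxyls; the new carbinol centre needs no control because 7 racemises by keto–enol exchange between its two equivalent carbonyl arms.

Step 5
Reactants: 7 2-hydroxy-5-methoxy-2-methylcyclohex-4-ene-1,3-dione
Product: 8 (5R,6R)-5,6-dihydroxy-3-methoxy-6-methylcyclohex-2-en-1-one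
Conditions: RuCl[(R,R)-TsDPEN](p-cymene) (2 mol %), HCO2H/Et3N (5:2), CH2Cl2, 30 °C
Reagents that add atoms: none
Why: Noyori asymmetric transfer hydrogenation run as a dynamic kinetic resolution (formally the desymmetrisation of a 2,2-disubstituted 1,3-dione) should reduce only the non-conjugated ketone, the catalyst setting C5 (5R expected for the (R,R)-ligand) and hydride delivery anti to the neighbouring C–OH bond giving the cis-diol, so that C6 is selected from the rapidly interconverting enantiomers of 7.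

Step 6
Reactants: 8 (5R,6R)-5,6-dihydroxy-3-methoxy-6-methylcyclohex-2-en-1-one; 5 2,4-bis(TBS-oxy)-6-methylbenzoyl chloride
Product: 9 (1R,6R)-6-hydroxy-3-methoxy-6-methyl-5-oxocyclohex-3-en-1-yl 2,4-bis(TBS-oxy)-6-methylbenzoate
Conditions: Et3N (2 equiv), DMAP (0.3 equiv), CH2Cl2, rt to 40 °C
Reagents that add atoms: none
Why: DMAP-catalysed acylation (nucleophilic acyl-transfer catalysis) should esterify the secondary hydroxyl only, the tertiary α-ketol hydroxyl being too hindered.

Step 7
Reactants: 9 (1R,6R)-6-hydroxy-3-methoxy-6-methyl-5-oxocyclohex-3-en-1-yl 2,4-bis(TBS-oxy)-6-methylbenzoate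
Product: 11 (1R,6R)-3,6-dihydroxy-6-methyl-5-oxo-4-[(phenylsulfonyl)methyl]cyclohex-3-en-1-yl 2,4-bis(TBS-oxy)-6-methylbenzoate, via free dione 10 (not isolated)
Conditions: 1 M HCl, THF, 0 °C to rt; then 37% aq. CH2O (1.5 equiv), PhSO2Na (1.5 equiv), rt
Reagents that add atoms: water, O; formaldehyde, C=O; sodium benzenesulfinate, [Na+].[O-]S(=O)c1ccccc1
Why: Acid hydrolysis of the vinylogous ester followed by a three-component Knoevenagel/sulfa-Michael (Mannich-type) sulfonylmethylation should place the CH2SO2Ph group on C2 of the 1,3-dione, its only doubly activated carbon, because sulfinic acid traps the transient 2-methylene dione.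

Step 8
Reactants: 11 (1R,6R)-3,6-dihydroxy-6-methyl-5-oxo-4-[(phenylsulfonyl)methyl]cyclohex-3-en-1-yl 2,4-bis(TBS-oxy)-6-methylbenzoate
Product: 12 (1R,6R)-6-hydroxy-6-methyl-5-oxo-4-[(phenylsulfonyl)methyl]-3-(triflyloxy)cyclohex-3-en-1-yl 2,4-bis(TBS-oxy)-6-methylbenzoate
Conditions: Tf2O (1.05 equiv), 2,6-lutidine (1.2 equiv), CH2Cl2, −78 °C
Reagents that add atoms: triflic anhydride, FC(F)(F)S(=O)(=O)OS(=O)(=O)C(F)(F)F
Why: Enol triflation of the 1,3-dione should occur on the oxygen remote from the quaternary carbinol carbon (less hindered, the other carbonyl being hydrogen-bonded to the tertiary hydroxyl), and the low temperature should suppress sulfinate loss and triflation of the tertiary alcohol.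

Step 9
Reactants: 12 (1R,6R)-6-hydroxy-6-methyl-5-oxo-4-[(phenylsulfonyl)methyl]-3-(triflyloxy)cyclohex-3-en-1-yl 2,4-bis(TBS-oxy)-6-methylbenzoate; 2 1-[(2S,3R)-3-methyloxiran-2-yl]ethan-1-one
Product: 15 (6R,7R)-7-hydroxy-7-methyl-3-[(2S,3R)-3-methyloxiran-2-yl]-8-oxo-5,6,7,8-tetrahydro-1H-isochromen-6-yl 2,4-bis(TBS-oxy)-6-methylbenzoate, via ene-dione sulfone 13 (not isolated), via Z-oxatriene 14 (not isolated)
Conditions: 2 (2.2 equiv), LiN(SiMe3)2 (2.1 equiv), THF, −78 °C; then 12, −78 °C to rt
Reagents that add atoms: none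
Why: The lithium enolate of 2 adds to C4a of the β-triflyloxy enone and triflate is expelled (vinylogous acyl substitution, as in the classical condensation of β-halovinyl ketones with ketone enolates) to give ene-dione 13. Its doubly activated C4 methylene is deprotonated by the second equivalent of base, and the dienolate expels benzenesulfinate from C1 in a vinylogous E1cB (1,6-) elimination, the reaction type known for base-induced sulfinate loss from allylic sulfones, which unveils the 1-oxatriene 14. Thermal disrotatory oxa-6π electrocyclisation of 14, the known dienone-to-2H-pyran valence isomerisation, then closes the pyran ring by joining the ketone oxygen to the exocyclic methylene carbon C1. No stereocentre is created, and the carbinol and epoxide centres are spectators because the epoxide α-hydrogen is not enolisable and the ester-bearing carbon is not acidic. The step needs carbon attack at C4a and not at C1, which the sulfone secures because it is no leaving group for direct displacement, and it needs the Z-dienone, which either geometric isomer can supply because sulfinate re-adds reversibly to the exocyclic enone and frees rotation about C4–C4a. The closed form should be the thermodynamic sink because ring A fixes the s-cis diene and the product is a push–pull vinylogous ester.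

Step 10
Reactants: 15 (6R,7R)-7-hydroxy-7-methyl-3-[(2S,3R)-3-methyloxiran-2-yl]-8-oxo-5,6,7,8-tetrahydro-1H-isochromen-6-yl 2,4-bis(TBS-oxy)-6-methylbenzoate
Product: 16 (6R,7R)-7-hydroxy-7-methyl-3-[(2S,3R)-3-methyloxiran-2-yl]-8-oxo-5,6,7,8-tetrahydro-1H-isochromen-6-yl 2,4-dihydroxy-6-methylbenzoate (CNP0323247.1)
Conditions: Bu4NF (2.2 equiv), AcOH (2.2 equiv), THF, 0 °C
Reagents that add atoms: none
Why: Buffered fluoride desilylation of the two aryl silyl ethers should be fast and should spare the hindered benzoate, the epoxide and the dienol ether.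

**Compound list**

1 | (E)-pent-3-en-2-one | C/C=C/C(C)=O | starting material
2 | 1-[(2S,3R)-3-methyloxiran-2-yl]ethan-1-one | CC(=O)[C@H]1O[C@@H]1C | intermediate
3 | orsellinic acid (2,4-dihydroxy-6-methylbenzoic acid) | Cc1cc(O)cc(O)c1C(=O)O | starting material
4 | tert-butyldimethylsilyl 2,4-bis[(tert-butyldimethylsilyl)oxy]-6-methylbenzoate | Cc1cc(O[Si](C)(C)C(C)(C)C)cc(O[Si](C)(C)C(C)(C)C)c1C(=O)O[Si](C)(C)C(C)(C)C | intermediate
5 | 2,4-bis[(tert-butyldimethylsilyl)oxy]-6-methylbenzoyl chloride | Cc1cc(O[Si](C)(C)C(C)(C)C)cc(O[Si](C)(C)C(C)(C)C)c1C(=O)Cl | intermediate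
6 | 5-methoxy-2-methylbenzene-1,3-diol | COc1cc(O)c(C)c(O)c1 | starting material
7 | 2-hydroxy-5-methoxy-2-methylcyclohex-4-ene-1,3-dione (racemic, configurationally labile) | COC1=CC(=O)C(C)(O)C(=O)C1 | intermediate
8 | (5R,6R)-5,6-dihydroxy-3-methoxy-6-methylcyclohex-2-en-1-one | O[C@@H]1CC(OC)=CC(=O)[C@]1(C)O | intermediate
9 | (1R,6R)-6-hydroxy-3-methoxy-6-methyl-5-oxocyclohex-3-en-1-yl 2,4-bis[(tert-butyldimethylsilyl)oxy]-6-methylbenzoate | Cc1cc(O[Si](C)(C)C(C)(C)C)cc(O[Si](C)(C)C(C)(C)C)c1C(=O)O[C@@H]1CC(OC)=CC(=O)[C@]1(C)O | intermediate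
10 | (1R,2R)-2-hydroxy-2-methyl-3,5-dioxocyclohexyl 2,4-bis[(tert-butyldimethylsilyl)oxy]-6-methylbenzoate | Cc1cc(O[Si](C)(C)C(C)(C)C)cc(O[Si](C)(C)C(C)(C)C)c1C(=O)O[C@@H]1CC(=O)CC(=O)[C@]1(C)O | intermediate
11 | (1R,6R)-3,6-dihydroxy-6-methyl-5-oxo-4-[(phenylsulfonyl)methyl]cyclohex-3-en-1-yl 2,4-bis[(tert-butyldimethylsilyl)oxy]-6-methylbenzoate (enol form) | Cc1cc(O[Si](C)(C)C(C)(C)C)cc(O[Si](C)(C)C(C)(C)C)c1C(=O)O[C@@H]1CC(O)=C(CS(=O)(=O)c2ccccc2)C(=O)[C@]1(C)O | intermediate
12 | (1R,6R)-6-hydroxy-6-methyl-5-oxo-4-[(phenylsulfonyl)methyl]-3-[(trifluoromethanesulfonyl)oxy]cyclohex-3-en-1-yl 2,4-bis[(tert-butyldimethylsilyl)oxy]-6-methylbenzoate | Cc1cc(O[Si](C)(C)C(C)(C)C)cc(O[Si](C)(C)C(C)(C)C)c1C(=O)O[C@@H]1CC(OS(=O)(=O)C(F)(F)F)=C(CS(=O)(=O)c2ccccc2)C(=O)[C@]1(C)O | intermediate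
13 | (1R,6R)-6-hydroxy-6-methyl-3-{2-[(2S,3R)-3-methyloxiran-2-yl]-2-oxoethyl}-5-oxo-4-[(phenylsulfonyl)methyl]cyclohex-3-en-1-yl 2,4-bis[(tert-butyldimethylsilyl)oxy]-6-methylbenzoate | Cc1cc(O[Si](C)(C)C(C)(C)C)cc(O[Si](C)(C)C(C)(C)C)c1C(=O)O[C@@H]1CC(CC(=O)[C@H]2O[C@@H]2C)=C(CS(=O)(=O)c2ccccc2)C(=O)[C@]1(C)O | intermediate
14 | (1R,2R,5Z)-2-hydroxy-2-methyl-4-methylidene-5-{2-[(2S,3R)-3-methyloxiran-2-yl]-2-oxoethylidene}-3-oxocyclohexyl 2,4-bis[(tert-butyldimethylsilyl)oxy]-6-methylbenzoate | Cc1cc(O[Si](C)(C)C(C)(C)C)cc(O[Si](C)(C)C(C)(C)C)c1C(=O)O[C@@H]1C/C(=C/C(=O)[C@H]2O[C@@H]2C)C(=C)C(=O)[C@]1(C)O | intermediate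
15 | (6R,7R)-7-hydroxy-7-methyl-3-[(2S,3R)-3-methyloxiran-2-yl]-8-oxo-5,6,7,8-tetrahydro-1H-isochromen-6-yl 2,4-bis[(tert-butyldimethylsilyl)oxy]-6-methylbenzoate | Cc1cc(O[Si](C)(C)C(C)(C)C)cc(O[Si](C)(C)C(C)(C)C)c1C(=O)O[C@@H]1CC2=C(COC([C@H]3O[C@@H]3C)=C2)C(=O)[C@]1(C)O | intermediate
16 | (6R,7R)-7-hydroxy-7-methyl-3-[(2S,3R)-3-methyloxiran-2-yl]-8-oxo-5,6,7,8-tetrahydro-1H-isochromen-6-yl 2,4-dihydroxy-6-methylbenzoate | Cc1cc(O)cc(O)c1C(=O)O[C@@H]1CC2=C(COC([C@H]3O[C@@H]3C)=C2)C(=O)[C@]1(C)O | target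

**Totals.** Total step count: 10. Longest linear sequence: 7 steps (steps 4 to 10, from 6 to 16).

**Steps most likely to fail**

Step 9. The basic enolate may deprotonate 12 at C5 or at the sulfonyl methylene instead of adding to C4a, which would lead to loss of the benzoate by β-elimination or to self-condensation. The fallback sets out from 12 and 2 and returns to the route at 15. Ketone 2 would be converted (Me3SiOTf, Et3N, CH2Cl2, 0 °C) into the silyl enol ether trimethyl({1-[(2S,3R)-3-methyloxiran-2-yl]ethenyl}oxy)silane F1. A fluoride-triggered Mukaiyama–Michael addition–elimination of this compound to 12 ((Me2N)3S+ Me3SiF2−, THF, −78 °C) should give 13 without any amide base, and 13 would be isolated. Separate treatment of 13 with DBU in MeCN at rt should then bring about the sulfinate elimination and the electrocyclisation to 15.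

Step 5. Hydride transfer may be slow or poorly face-selective because 7 rests largely as its enol, or reduction may outrun racemisation. The fallback sets out from 7 and returns at 8. Luche reduction (NaBH4, CeCl3·7H2O, MeOH, −40 °C) should give the racemic cis-diol rac-(5R,6R)-5,6-dihydroxy-3-methoxy-6-methylcyclohex-2-en-1-one F2. Lipase-catalysed transesterification (Candida antarctica lipase B, vinyl acetate, tBuOMe) is expected to acylate the 5R enantiomer, giving (1R,6R)-6-hydroxy-3-methoxy-6-methyl-5-oxocyclohex-3-en-1-yl acetate F3, which would be separated from the unreacted antipode. Methanolysis (K2CO3, MeOH, 0 °C) should then give 8.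

Step 4. Oxygen transfer may go to the unsubstituted ortho carbons, with over-oxidation to a quinone. The fallback sets out from 6 and returns at 7. Wessely acetoxylation (Pb(OAc)4, AcOH/CHCl3, 0 °C), which favours the alkyl-bearing ortho carbon, should give the quinol acetate 4-methoxy-1-methyl-2,6-dioxocyclohex-3-en-1-yl acetate F4. Mild methanolysis (K2CO3, MeOH, 0 °C) should then free 7.

Further compounds
F1 | step 9 | trimethyl({1-[(2S,3R)-3-methyloxiran-2-yl]ethenyl}oxy)silane | C=C(O[Si](C)(C)C)[C@H]1O[C@@H]1C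
F2 | step 5 | rac-(5R,6R)-5,6-dihydroxy-3-methoxy-6-methylcyclohex-2-en-1-one (racemic cis-diol) | O[C@@H]1CC(OC)=CC(=O)[C@]1(C)O.O[C@H]1CC(OC)=CC(=O)[C@@]1(C)O
F3 | step 5 | (1R,6R)-6-hydroxy-3-methoxy-6-methyl-5-oxocyclohex-3-en-1-yl acetate | CC(=O)O[C@@H]1CC(OC)=CC(=O)[C@]1(C)O
F4 | step 4 | 4-methoxy-1-methyl-2,6-dioxocyclohex-3-en-1-yl acetate (racemic) | COC1=CC(=O)C(C)(OC(C)=O)C(=O)C1
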